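## Assumption
4-(tert-Butyldimethylsilyloxy)benzoyl chloride, prepared from 4-hydroxybenzoic acid, is treated as an acylating reagent like TBSCl. It is not numbered as a building block.

## Retrosynthetic overview
1. Ferugin is the free phenol of a TBS-protected aryl ester, so the last step is aryl-silyl cleavage.
2. The seven-membered ring is closed last, by a SmI₂ ketyl–alkyne 7-exo-dig cyclization. This forms the ring, the secondary allylic alcohol and the exocyclic =CH₂ in one step.
3. The cyclization precursor is an alkyne-aldehyde cyclopentane. The tertiary carbinol comes from iPr–Ce addition anti to the neighbouring side chain, and the aldehyde from oxidative cleavage of an allyl group.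
4. The cyclopentane comes from one pot: asymmetric conjugate allylation of 3-methylcyclopentenone, aldol with 3-butynal, and O-aroylation. This sets the quaternary centre, the ring-fusion CH and the ester carbinol.
5. Ring order: cyclopentane first (ionic chemistry), cycloheptane last (radical).

## Forward route

**Step 1**
Reactants: 1 (but-3-yn-1-ol)
Product: 2 (but-3-ynal)
Conditions: Dess–Martin periodinane, NaHCO₃, CH₂Cl₂, 0 °C → rt, 1 h. Filter through Celite and use the cold solution at once.
Reagents that add atoms: none
Why: Dess–Martin oxidation of a primary alcohol to an aldehyde. It is mild enough that the terminal alkyne does not isomerize, and no stereocentre is involved.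

**Step 2**
Reactants: 3 (3-methylcyclopent-2-en-1-one), 2 (but-3-ynal)
Product: 4, (1S)-1-[(1S,5R)-5-methyl-2-oxo-5-(prop-2-en-1-yl)cyclopentyl]but-3-yn-1-yl 4-[(tert-butyldimethylsilyl)oxy]benzoate
Conditions: (a) allylMgBr, CuBr·SMe₂ (5 mol%), chiral ferrocenyl diphosphine ligand (Josiphos type, 6 mol%), t-BuOMe/THF, −78 °C. (b) Add 2, −78 °C. (c) Add the aroyl chloride and DMAP (cat.), −78 → 0 °C.
Reagents that add atoms: allylmagnesium bromide (C=CC[Mg]Br); 4-(tert-butyldimethylsilyloxy)benzoyl chloride (CC(C)(C)[Si](C)(C)Oc1ccc(cc1)C(Cl)=O)
Why: Proposed new method: a chiral Cu–allyl species adds to the β-carbon of the β,β-disubstituted enone to give a Mg enolate with the quaternary carbon in the R configuration (ligand enantiomer chosen for this). That enolate is regiospecific at C2, and the aldehyde attacks its face cis to the smaller Me group, so the new C–C bond ends up trans to the allyl group. The aldolate is acylated in situ to prevent retro-aldol or epimerization. The configuration at the carbinol carbon comes from the closed, chelated aldol transition state, and the diastereomers are separated by chromatography. The closest known chemistry is Cu/Josiphos asymmetric conjugate addition of Grignards to 3-methylcyclopentenone, combined with Noyori-type conjugate addition/aldol/acylation.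

**Step 3**
Reactants: 4
Product: 5, (1S)-1-[(1S,2R,5R)-2-hydroxy-5-methyl-2-(propan-2-yl)-5-(prop-2-en-1-yl)cyclopentyl]but-3-yn-1-yl 4-(TBS-oxy)benzoate
Conditions: iPrMgCl·LiCl (3.5 equiv), CeCl₃ (3.5 equiv), THF, −78 °C, 2 h; quench at −78 °C with sat. NH₄Cl.
Reagents that add atoms: isopropylmagnesium chloride (CC(C)[Mg]Cl)
Why: Organocerium 1,2-addition to a hindered ketone. The nucleophile is much less basic and reducing than the Grignard, so enolization, β-hydride reduction and ester attack are suppressed, and the extra equivalents cover deprotonation of the alkyne C–H. The face bearing the adjacent aroyloxy side chain and the Me group is the more hindered one, so iPr enters from the opposite face, on the same side as the allyl group, which is only a 1,3-interaction. This puts iPr trans and OH cis to the side chain, giving the target's tertiary carbinol (R).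

**Step 4**
Reactants: 5
Product: 6, (1S)-1-[(1S,2R,5R)-2-hydroxy-5-methyl-5-(2-oxoethyl)-2-(propan-2-yl)cyclopentyl]but-3-yn-1-yl 4-(TBS-oxy)benzoate
Conditions: OsO₄ (2 mol%), NaIO₄ (4 equiv), 2,6-lutidine (2 equiv), dioxane/H₂O 3:1, rt, 3 h.
Reagents that add atoms: sodium periodate (O source; [Na+].[O-]I(=O)(=O)=O)
Why: Lemieux–Johnson cleavage of the terminal alkene to the aldehyde. OsO₄ reacts with the monosubstituted alkene far faster than with the terminal alkyne. The CH₂CHO arm is trans to the tertiary OH, so no bridged lactol forms, and no stereocentre is touched.

**Step 5**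
Reactants: 6
Product: 7, TBS-protected ferugin: (4-(TBS-oxy)benzoate of the cycloheptane-fused tertiary alcohol with exocyclic methylene and secondary allylic OH)
Conditions: SmI₂ (3 equiv), HMPA (12 equiv), t-BuOH (2 equiv), THF, −78 °C → rt; substrate added by syringe pump to 2 mM.
Reagents that add atoms: none (SmI₂ is the electron donor; H comes from t-BuOH/THF)
Why: Proposed new method: SmI₂ reduces the aldehyde to a ketyl radical, which adds 7-exo-dig to the internal alkyne carbon (attack at the terminal carbon would be 8-endo). The exocyclic vinyl radical is then reduced and protonated, or abstracts H, to give the =CH₂, so ring, allylic alcohol and methylene form in one step. The closest known chemistry is SmI₂ ketyl–alkyne cyclization (5- and 6-exo-dig, Molander/Reissig type). The new carbinol centre is set in a chair-like transition state with the bulky Sm(III)(HMPA)ₙ alkoxide pseudo-equatorial, possibly chelated by the aroyloxy carbonyl. This is expected to give the target's carbinol configuration, with any minor epimer separable.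

**Step 6**
Reactants: 7
Product: 8, ferugin
Conditions: TBAF (1.5 equiv), AcOH (1.5 equiv), THF, 0 °C → rt, 1 h.
Reagents that add atoms: none
Why: Buffered fluoride cleaves the aryl TBS ether selectively. The hindered secondary aryl ester, the allylic alcohol, the tertiary alcohol and the exocyclic alkene are unaffected, and no stereocentre is touched.

## Compound list
1 | but-3-yn-1-ol | C#CCCO | starting material
2 | but-3-ynal | C#CCC=O | intermediate (aldol electrophile)
3 | 3-methylcyclopent-2-en-1-one | CC1=CC(=O)CC1 | starting material
4 | ketone ester (Step 2 product) | C#CC[C@H](OC(=O)c1ccc(O[Si](C)(C)C(C)(C)C)cc1)[C@@H]2[C@](C)(CCC2=O)CC=C | intermediate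
5 | tertiary alcohol | C#CC[C@H](OC(=O)c1ccc(O[Si](C)(C)C(C)(C)C)cc1)[C@@H]2[C@](C)(CC[C@@]2(O)C(C)C)CC=C | intermediate
6 | alkyne-aldehyde | C#CC[C@H](OC(=O)c1ccc(O[Si](C)(C)C(C)(C)C)cc1)[C@@H]2[C@](C)(CC[C@@]2(O)C(C)C)CC=O | intermediate
7 | TBS-protected ferugin | C=C1C[C@H](OC(=O)c2ccc(O[Si](C)(C)C(C)(C)C)cc2)[C@@H]2[C@](C)(CC[C@@]2(O)C(C)C)C[C@@H]1O | intermediate
8 | ferugin | C=C1C[C@H](OC(=O)c2ccc(O)cc2)[C@@H]2[C@](C)(CC[C@@]2(O)C(C)C)C[C@@H]1O | target

## Totals
Total steps: 6.
Longest linear sequence: 6 steps (Steps 1–6: 1 → 2 → 4 → 5 → 6 → 7 → 8). The branch from 3-methylcyclopentenone (3) is 5 steps (Steps 2–6).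

## Three steps most likely to fail
1. **Step 5 (SmI₂ 7-exo-dig cyclization):** low yield from pinacol dimerization or simple reduction, or the wrong carbinol epimer. Fallback: use 3-bromobut-3-enal in Step 2 instead of 2, then close the ring by intramolecular Nozaki–Hiyama–Kishi coupling (CrCl₂/NiCl₂) of the vinyl bromide with the aldehyde. This is a polar ring closure that gives the same exocyclic-methylene allylic alcohol. If the carbinol epimer is wrong, oxidize to the enone and reduce it (CBS or Luche).
2. **Step 2 (three-component coupling):** the Mg enolate may simply deprotonate the very acidic 3-butynal, the allyl Grignard may add 1,2, and ee and facial selectivity may be poor. Fallback: racemic Sakurai allylation (allylTMS/TiCl₄) of 3, then LDA aldol with 2, then O-aroylation, with the enantiomers resolved by preparative chiral HPLC at compound 4.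
3. **Step 3 (isopropyl addition):** the ketone is hindered, so reduction or 1,3-acyl migration to the tertiary alkoxide is possible. Fallback: trap the aldolate in Step 2 as the TES ether, add iPr–Ce, then remove the TES group and selectively aroylate the secondary alcohol (tertiary OH untouched) before the SmI₂ step.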